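Readings and results were computed with made-up constants; noise was put on by code.

In a one-step world free monomer would pass into monomer in chains at one constant and the readings would give the length directly, but a length also needs the number of chains, which no reading shows.

| flask | free monomer | initiator | remark | time |
|---|---|---|---|---|
| spring | 0.58 M | 20 mM | run made earlier |  |
| noon | 0.20 M | 20 mM | run made earlier |  |
| Thursday's | 0.39 M | 20 mM |  | 25 h |
| Monday's | 0.39 M | 5.0 mM |  | 25 h |

| run | time / h | monomer in chains / % | free monomer / % |
|---|---|---|---|
| spring | 0.667 | 4.1 | 95.5 |
| spring | 1.33 | 14.0 | 88.7 |
| spring | 2.50 | 21.7 | 77.0 |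
| spring | 5.00 | 42.7 | 56.9 |
| spring | 8.00 | 60.7 | 39.3 |
| noon | 0.833 | 4.6 | 96.2 |
| noon | 2.00 | 9.3 | 91.6 |
| noon | 4.00 | 18.1 | 83.4 |
| noon | 6.00 | 26.4 | 72.0 |
| noon | 8.00 | 34.7 | 63.6 |

(standard deviation of a reading: 1 percentage point)

- the average divides the monomer in chains by the number of chains begun, living and dead together
- the earlier runs do not show the number of chains; that part of a forecast is a guess
- no earlier run changes the charge of initiator; that part of a forecast is a guess

1. which of the two ends with the longer chains by the average number of monomer units in a chain (chains begun, living or dead) ("neither" if they lie within 10 %) (Thursday's / Monday's / neither)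
2. average number of monomer units in a chain (chains begun, living or dead) at the end, Thursday's
3. average number of monomer units in a chain (chains begun, living or dead) at the end, Monday's

Read as a first-order loss, the last readings give a constant of 0.117 h⁻¹ for the spring run and 0.0566 h⁻¹ for the noon run. Thursday's 0.39 M is the mean of those two charges, so the reckoning here takes the mean constant, 0.0867 h⁻¹.

Suppose each growing chain adds units in step with [free monomer]. Its length is then a growth constant times the charge times the integral of [free monomer] over time divided by the charge, and the number of chains cancels. For Thursday's flask that integral comes to 10.2 h: the hours of growth at full charge, here called the growth time.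

Time first: in Thursday's flask the growth time climbs towards 11.5 h, so 25 h has used most of it. Free monomer next: the spring charge at 25 h gives a shorter growth time, 8.10 h, yet charge times growth time is 1.18 times Thursday's. Initiator last, and here the reckoning guesses: the constant follows the charge, so Monday's quarter of the charge gives 0.0217 h⁻¹ and a growth time of 19.3 h. Monday's chains should therefore be 1.89 times as long as Thursday's.

The forecast also names Monday's, but with 25 and 75 units, a ratio of 3.00, and it warns: “Chain count is also a guess”.

The flask gives Monday's, with 60.7 units on Thursday's and 117 on Monday's, a ratio of 1.93.

    free monomer + initiator → living end + monomer in chains (k = 1.50 M⁻¹ h⁻¹)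
    free monomer + living end → monomer in chains + living end, rate k2*[living end]*[free monomer] (k = 16.0 M⁻¹ h⁻¹)
    initiator → spent initiator (k = 1.40 h⁻¹)

In Thursday's flask half of the passing of initiator into spent initiator up to 25 h is done by 0.354 h, while half of the passing of free monomer into monomer in chains is done by 6.93 h. At 12.5 h initiator stands at 0 % and living end at 0.00577 M, as it does at 25.0 h, and free monomer falls pseudo-first-order. Thursday's 10.3 % of free monomer left gives a growth time of 9.86 h, and its length then gives a growth constant of 15.8 M⁻¹ h⁻¹. Thursday's flask with 1.6 M of free monomer leaves 0.709 %, a growth time of 5.02 h; that constant puts its length at 127 units, and it ends at 127.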